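The data were computed for an exercise; noise was put on by code.

Start with an easy step: call S the substrate and target taken together, in percent of the substrate charged. In the scheme the reversible step moves material within S, and the step to side product takes it out of S. Here is the flask, followed so far, and what is asked of it.

common to all: substrate 20 mM; gas phase 3.9 mM (held)
- theta: protic impurity 1 mM; the very flask that is asked about, followed so far
- flask: protic impurity 1.00 mM; time 15 min

- theta (time / min: substrate / %, target / %, side product / %): 0.200: 99, 2, 1; 0.500: 93, 6, 2; 1.33: 78, 19, 5; 2.50: 68, 24, 5

(each reading ± 1.5 percentage points)

- at the start none of the gas is dissolved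
- steps thought possible: gas phase <-> dissolved gas; substrate + dissolved gas <-> target; dissolved gas + protic impurity -> quenched reagent; substrate -> side product

- substrate present at 15 min, in percent of the substrate charged
- target present at 15 min, in percent of the substrate charged
- side product present at 15 min, in percent of the substrate charged
- concentration of dissolved gas at 15 min, in mM

My own reckoning begins at the last reading, with its scatter of 1.5 percentage points. There S is what the side product has not taken. Let k be the first-order constant of the leak to side product, and use the mean substrate so far:

S = 95.0%, k ≈ 0.0238 min⁻¹

Let r be target over substrate, read as 0.353. A fraction 1/(1+r) of S is then substrate, and S shrinks as a pre-equilibrium with a slow leak: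

S(15 min) ≈ 76.2%, so substrate 56.4%, target 19.9%

The weak link is r, which climbs across the readings so far. Its slope between readings shrinks by a factor g per step, so I sum the steps still to come:

g ≈ 0.433, final r ≈ 0.437

Then λ = k/(1+r) = 0.0166 min⁻¹ is the pool's leak constant, the first-order constant with which S decays. I commit to these values:

S = 77.2%: substrate 53.8%, target 23.5%, side product 22.8%, dissolved gas 3.9 mM

The forecast, made from the same runs, gives substrate 53%, target 24%, side product 23% and dissolved gas 3.8 mM. Its ground for the side product is that “this step is irreversible and should keep draining substrate through the equilibrium”.

The flask gives substrate 49.0%, target 25.8%, side product 25.2% and dissolved gas 3.91 mM.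

    gas phase ⇌ dissolved gas, rate k1*(csat - [dissolved gas]) (kL = 5.40 min⁻¹)
    substrate + dissolved gas ⇌ target (K = 130 M⁻¹, k = 74.0 M⁻¹ min⁻¹)
    dissolved gas + protic impurity → quenched reagent (k = 19.0 M⁻¹ min⁻¹)
    substrate → side product (k = 0.0280 min⁻¹)

In this flask at 15.0 min, substrate enters target by the forward step alone 10 times as fast as it goes to side product, and the half-life of substrate by that forward rate alone is 2.4 min, short against the 15 min of the run, and S between 7.50 min and 15 min falls with a constant of 0.0184 min⁻¹, beside λ = 0.0166 min⁻¹. Carried to the same flask read at 1.0 h, λ gives S = 36.6%, and that flask holds S = 32.7%.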